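**Retrosynthetic overview**
1. The C–geranyl bond at the quaternary carbon is made last. An enantioselective dearomative allylic alkylation of a fully aromatic methylene-bis(acylphloroglucinol) with geranyl acetate turns the second benzene ring into ring C and sets the only stereocentre.
2. The methylene bridge comes from an ortho-quinone methide, released from a cyclic benzylic boronate (ring D), and 3-methylphloroacetophenone.
3. Key step: ring D (a 1,3,2-dioxaborinine that carries the bridge carbon and masks O-5) and pyran ring B are both annulated onto phlorobutyrophenone in one flask with PhB(OH)2, CH2O and prenal.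
4. The carbocycles A and C are bought as phloroglucinol and 2-methylphloroglucinol, and each is acylated once (Friedel–Crafts).
5. Ring order: D, then B in the same operation. D is opened again when the bridge is made, and ring C arises by dearomatisation in the last step.

The ligand enantiomer is chosen to give the (R)-centre. The sense of induction must be confirmed by ECD or X-ray. The target is treated as the dienol-one tautomer of the given SMILES, since tautomerism does not touch the quaternary carbon.

**Step 1**
Reactants: 1 phloroglucinol (benzene-1,3,5-triol); 2 butyryl chloride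
Product: 3 phlorobutyrophenone [1-(2,4,6-trihydroxyphenyl)butan-1-one]
Conditions: AlCl3 (3.5 equiv), CH2Cl2/MeNO2, 0 → 40 °C, 4 h; ice/1 M HCl
Reagents that add atoms: butyryl chloride 2, CCCC(=O)Cl
Why: Friedel–Crafts acylation of the very electron-rich triol stops after one acyl group because the chelated aryl ketone deactivates the ring, and since all three ring CH positions are equivalent there is no regiochemical issue and no stereocentre.

**Step 2 (key step)**
Reactants: 3 phlorobutyrophenone; 4 paraformaldehyde; 5 phenylboronic acid; 6 prenal (3-methylbut-2-enal)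
Product: 9 chromeno-dioxaborinine [8-butanoyl-7-hydroxy-2,2-dimethyl-2H-chromene whose O-5 and C-6–CH2O are closed through B–Ph to a six-membered 1,3,2-dioxaborinine], via benzodioxaborinine 7 (not isolated), via vinyl ortho-quinone methide 8 (not isolated)
Conditions: PhB(OH)2 (1.1 equiv), (CH2O)n (1.05 equiv, portions), EtCO2H (0.3 equiv), PhMe, reflux, Dean–Stark, 3 h; then, same flask, PhB(OH)2 (1.0 equiv), prenal (2 equiv), reflux, 16 h; short silica plug or crystallisation
Reagents that add atoms: paraformaldehyde 4, C=O; phenylboronic acid 5, OB(O)c1ccccc1; prenal 6, CC(C)=CC=O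
Why: Proposed new method: the boronic acid esterifies the free and most acidic OH para to the ketone, delivers CH2O to the neighbouring carbon through a six-membered transition state (Nagata-type templated ortho-hydroxyalkylation) and stays on as the stable ring D of 7, which masks that oxygen and slightly deactivates the arene against a second CH2O; prenal can then only attack the last free carbon and lose water towards the ketone-flanked OH, giving 8, whose oxa-6π electrocyclisation closes ring B on the required oxygen (8-acyl series); the closest known reaction types are the phenylboronic acid-mediated synthesis of 2H-chromenes from phenols and enals (including multiple annulation of phloroglucinol) and the preparation of isolable 2-phenyl-4H-1,3,2-benzodioxaborinines from phenols and paraformaldehyde; no stereocentre is formed.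

**Step 3**
Reactants: 10 2-methylphloroglucinol (2-methylbenzene-1,3,5-triol); 11 acetyl chloride
Product: 12 3-methylphloroacetophenone [1-(2,4,6-trihydroxy-3-methylphenyl)ethan-1-one]
Conditions: AlCl3 (3.5 equiv), CH2Cl2/MeNO2, 0 → 40 °C, 3 h; ice/1 M HCl
Reagents that add atoms: acetyl chloride 11, CC(=O)Cl
Why: Friedel–Crafts acylation in which the two free ring positions are equivalent by symmetry, so a single monoketone forms and the new ketone suppresses a second acylation.

**Step 4**
Reactants: 9 chromeno-dioxaborinine; 12 3-methylphloroacetophenone (1.1 equiv)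
Product: 14 1-[6-(3-acetyl-2,4,6-trihydroxy-5-methylbenzyl)-5,7-dihydroxy-2,2-dimethyl-2H-chromen-8-yl]butan-1-one, via ortho-quinone methide 13 (not isolated)
Conditions: K2CO3 (20 mol %), THF/H2O 4:1, 40 °C, 4–6 h; 0.5 M HCl
Reagents that add atoms: none
Why: Phenolate formation at the free 7-OH expels the benzylic boronate oxygen (ring D opens and water takes boron off O-5) to give 13, the same intermediate as in formaldehyde couplings of acylphloroglucinols; ring A has no free carbon left and cannot self-condense, so the single free ring carbon of 12 adds in a conjugate (Michael/Friedel–Crafts type) manner and rearomatises to the unsymmetrical diarylmethane only; no stereocentre is formed.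

**Step 5**
Reactants: 14 diarylmethane; 15 geranyl acetate (1.1 equiv)
Product: 16 target, (4R)-2-acetyl-6-[(8-butanoyl-5,7-dihydroxy-2,2-dimethyl-2H-chromen-6-yl)methyl]-4-[(2E)-3,7-dimethylocta-2,6-dien-1-yl]-3,5-dihydroxy-4-methylcyclohexa-2,5-dien-1-one
Conditions: Pd2(dba)3·CHCl3 (2.5 mol %), DACH-phenyl Trost ligand (7.5 mol %) of the handedness that delivers (4R)-16, K2CO3 (1.1 equiv), degassed 1,4-dioxane, 20 °C, 16 h; 0.5 M HCl
Reagents that add atoms: geranyl acetate 15, CC(=O)OC/C=C(\C)CCC=C(C)C
Why: Proposed new method: the chiral zerovalent palladium complex ionises 15 to a π-geranyl cation that the ambident phenolate of 14 attacks at the unhindered CH2 terminus (linear product, E geometry kept because capture outruns π-σ-π isomerisation); O-allylation is reversible under palladium and every ring carbon is substituted, so the reaction funnels into irreversible dearomative C-alkylation at the least hindered site, the methyl-bearing carbon, and the ligand pocket tells the two faces apart through the very different flanks (acetyl against the bulky chromenylmethyl arm) to set the (R)-quaternary centre; the closest known reaction types are the Tsuji–Trost asymmetric allylic dearomatisation of naphthols and phenols and the achiral palladium-catalysed dearomative allylation of acylphloroglucinols.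

**Compound list**
1 | phloroglucinol | Oc1cc(O)cc(O)c1 | starting material
2 | butyryl chloride | CCCC(=O)Cl | starting material
3 | phlorobutyrophenone, 1-(2,4,6-trihydroxyphenyl)butan-1-one | CCCC(=O)c1c(O)cc(O)cc1O | intermediate
4 | paraformaldehyde, HO(CH2O)nH (SMILES of the CH2O unit it delivers) | C=O | starting material
5 | phenylboronic acid | OB(O)c1ccccc1 | starting material
6 | prenal, 3-methylbut-2-enal | CC(C)=CC=O | starting material
7 | 1-(5,7-dihydroxy-2-phenyl-4H-1,3,2-benzodioxaborinin-6-yl)butan-1-one (not isolated) | CCCC(=O)c1c(O)cc2OB(c3ccccc3)OCc2c1O | intermediate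
8 | vinyl ortho-quinone methide of 7, with a 3-methylbut-2-enylidene group on the last free carbon and C=O next to the acyl carbon (not isolated) | CCCC(=O)C1=C(O)C2=C(OB(c3ccccc3)OC2)C(=CC=C(C)C)C1=O | intermediate
9 | chromeno-dioxaborinine, 8-butanoyl-7-hydroxy-2,2-dimethyl-2H-chromene with O-5/C-6–CH2O closed by B–Ph | CCCC(=O)c1c(O)c2COB(c3ccccc3)Oc2c2C=CC(C)(C)Oc12 | intermediate
10 | 2-methylphloroglucinol | Cc1c(O)cc(O)cc1O | starting material
11 | acetyl chloride | CC(=O)Cl | starting material
12 | 1-(2,4,6-trihydroxy-3-methylphenyl)ethan-1-one | CC(=O)c1c(O)cc(O)c(C)c1O | intermediate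
13 | 8-butanoyl-5-hydroxy-2,2-dimethyl-6-methylidene-2H-chromen-7(6H)-one (not isolated) | CCCC(=O)C1=C2OC(C)(C)C=CC2=C(O)C(=C)C1=O | intermediate
14 | 1-[6-(3-acetyl-2,4,6-trihydroxy-5-methylbenzyl)-5,7-dihydroxy-2,2-dimethyl-2H-chromen-8-yl]butan-1-one | CCCC(=O)c1c(O)c(Cc2c(O)c(C)c(O)c(C(C)=O)c2O)c(O)c2c1OC(C)(C)C=C2 | intermediate
15 | geranyl acetate, (2E) | CC(=O)OC/C=C(\C)CCC=C(C)C | starting material
16 | CNP0152509.1, (4R), (2E) | CCCC(=O)c1c(O)c(CC2=C(O)[C@@](C)(C/C=C(\C)CCC=C(C)C)C(O)=C(C(C)=O)C2=O)c(O)c2c1OC(C)(C)C=C2 | target

**Totals:** 5 steps. The longest linear sequence is 4 steps (1 → 2 → 4 → 5); step 3 is a one-step side branch.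

**Steps most likely to fail**

Step 2 carries the most risk. The first boronate may form on a ketone-flanked OH instead of the para OH. Boron may migrate under the acidic reflux and let ring B close on the wrong oxygen. Ring D may also release its quinone methide early and give methylene-bridged oligomers. The fallback sets out from 3 and comes back at 14, and it drops the template in favour of stepwise amine chemistry.
- Ethylenediammonium diacetate-catalysed Knoevenagel/oxa-6π condensation of 3 with 6 (PhMe, 80 °C) gives, after chromatographic removal of the 6-acyl regioisomer, 1-(5,7-dihydroxy-2,2-dimethyl-2H-chromen-8-yl)butan-1-one F1.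
- Mannich aminomethylation at its only free ring carbon (aq. CH2O, Me2NH, EtOH, rt) gives 1-{6-[(dimethylamino)methyl]-5,7-dihydroxy-2,2-dimethyl-2H-chromen-8-yl}butan-1-one F2.
- Heating F2 with 12 in dioxane at 90 °C expels the amine, passes through 13 and delivers 14.

Step 5 is next. Alkylation could occur at the bridge-bearing carbons of either ring, and the ee is unknown for this new class of nucleophile. The fallback sets out from 14 and comes back at 16, and it separates bond formation from stereocontrol.
- Classical SN2 alkylative dearomatisation with geranyl bromide (KOH, MeOH/H2O, 0 °C) gives the racemic target F4.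
- The strongly acidic enolised β-triketone of F4 is resolved by fractional crystallisation of the 1-phenylethylammonium salt of the (4R)-acid F5, formed with the appropriate amine enantiomer.
- Dilute HCl liberates 16, with ee checked on a chiral phase.

Step 4 is third. Intermediate 13 may simply rehydrate or dimerise, and base can scramble the methylene bridge into symmetrical dimers. The fallback sets out from 9 and comes back at 14, and it stores the quinone methide as an isolable sulfone.
- Opening ring D with 4-methylbenzenesulfinic acid (aq. EtOH, rt) gives crystalline 1-{5,7-dihydroxy-2,2-dimethyl-6-[(4-methylphenyl)sulfonylmethyl]-2H-chromen-8-yl}butan-1-one F3.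
- Under biphasic aq. NaHCO3/CH2Cl2 at 0 °C, F3 releases 13 slowly in the presence of excess 12. The stationary concentration of 13 therefore stays low and cross-coupling to 14 wins.

**Further compounds**
F1 | step 2 | 1-(5,7-dihydroxy-2,2-dimethyl-2H-chromen-8-yl)butan-1-one | CCCC(=O)c1c(O)cc(O)c2c1OC(C)(C)C=C2
F2 | step 2 | 1-{6-[(dimethylamino)methyl]-5,7-dihydroxy-2,2-dimethyl-2H-chromen-8-yl}butan-1-one | CCCC(=O)c1c(O)c(CN(C)C)c(O)c2c1OC(C)(C)C=C2
F3 | step 4 | 1-{5,7-dihydroxy-2,2-dimethyl-6-[(4-methylphenyl)sulfonylmethyl]-2H-chromen-8-yl}butan-1-one | CCCC(=O)c1c(O)c(CS(=O)(=O)c2ccc(C)cc2)c(O)c2c1OC(C)(C)C=C2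
F4 | step 5 | racemic target | CCCC(=O)c1c(O)c(CC2=C(O)C(C)(C/C=C(\C)CCC=C(C)C)C(O)=C(C(C)=O)C2=O)c(O)c2c1OC(C)(C)C=C2
F5 | step 5 | 1-phenylethylammonium salt of the (4R)-acid (one amine enantiomer, its stereocentre left unspecified in the SMILES) | CCCC(=O)c1c(O)c(CC2=C([O-])[C@@](C)(C/C=C(\C)CCC=C(C)C)C(O)=C(C(C)=O)C2=O)c(O)c2c1OC(C)(C)C=C2.CC([NH3+])c1ccccc1
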